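**Retrosynthetic overview**
- The three silyl ethers come off last. Ring C is closed just before that by intramolecular Friedel–Crafts acylation (C4–C4a) of an (S)-3-aryloxy-2-arylpropanoic acid onto the phloroglucinol-derived ring A.
- The acid comes from oxidation of an (R)-3-aryloxy-2-arylpropan-1-ol. The key step makes that alcohol by enantioselective desymmetrising opening of a mirror-symmetric 3-aryloxetane with a phloroglucinol-derived phenol, so the O1–C2 bond and the C3 stereocentre form in one event.
- The 3-aryloxetane comes from Ni-catalysed coupling of the ring B aryl bromide with 3-bromooxetane. The ring B bromide comes from 4-bromo-3-methoxyphenol by O-tert-prenylation, aromatic Claisen rearrangement (prenyl to C5') and silylation.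
- The phenol partner comes from phloroglucinol by twofold silylation.
- Ring order: ring B and ring A are bought as arenes, the oxetane is attached and then opened, and ring C is formed last.

Assumption: CIP analysis of the given SMILES gives the (3S)-isoflavanone; compounds 2 and 7 are taken as commercial; the sense of induction of the acid catalyst in step 6 is provisional ((S)-STRIP = (S)-6,6'-bis(2,4,6-triisopropylphenyl)-1,1'-spirobiindane-7,7'-diyl hydrogen phosphate), and its antipode is used if the first run gives the other enantiomer.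

**Step 1**
Reactants: 1 4-bromo-3-methoxyphenol; 2 tert-butyl 2-methylbut-3-en-2-yl carbonate
Product: 3 1-bromo-2-methoxy-4-[(2-methylbut-3-en-2-yl)oxy]benzene
Conditions: Pd(PPh3)4 (2 mol %), THF, 0 °C
Reagents that add atoms: none
Why: Decarboxylative Tsuji–Trost O-allylation, in which the tertiary carbonate ionises to a 1,1-dimethyl-π-allyl palladium complex and the phenoxide attacks its more substituted terminus under kinetic control to give the reverse-prenyl ether, while the electron-rich C–Br bond does not add to zerovalent palladium at 0 °C.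

**Step 2**
Reactants: 3 1-bromo-2-methoxy-4-[(2-methylbut-3-en-2-yl)oxy]benzene
Product: 5 4-bromo-5-methoxy-2-(3-methylbut-2-en-1-yl)phenol, via ortho-dienone 4 (not isolated)
Conditions: Eu(fod)3 (10 mol %), toluene, 80 °C
Reagents that add atoms: none
Why: Aromatic Claisen rearrangement ([3,3]-sigmatropic shift) that delivers the allyl terminus to the free ortho carbon para to OMe (the other ortho site is flanked by the Br-buttressed OMe), dearomatising the ring to dienone 4, which re-aromatises by tautomerisation with the prenyl group where the target has it.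

**Step 3**
Reactants: 5 4-bromo-5-methoxy-2-(3-methylbut-2-en-1-yl)phenol
Product: 6 [4-bromo-5-methoxy-2-(3-methylbut-2-en-1-yl)phenoxy](tert-butyl)dimethylsilane
Conditions: TBSCl, imidazole, DMF, rt
Reagents that add atoms: tert-butyldimethylsilyl chloride, CC(C)(C)[Si](C)(C)Cl
Why: Standard phenol silylation; the aryl TBS ether blocks acid-induced chroman formation with the neighbouring prenyl group, survives steps 4–8 and leaves under non-basic fluoride at the end.

**Step 4**
Reactants: 6 [4-bromo-5-methoxy-2-(3-methylbut-2-en-1-yl)phenoxy](tert-butyl)dimethylsilane; 7 3-bromooxetane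
Product: 8 3-[4-(tert-butyldimethylsilyloxy)-2-methoxy-5-(3-methylbut-2-en-1-yl)phenyl]oxetane
Conditions: NiI2 (10 mol %), 4,4'-di-tert-butyl-2,2'-bipyridine (10 mol %), NaI (25 mol %), pyridine (10 mol %), Zn (2 equiv), DMA, 60 °C
Reagents that add atoms: none
Why: Nickel-catalysed reductive cross-electrophile coupling, in which the aryl bromide adds to low-valent nickel, the oxetan-3-yl radical from the alkyl bromide is captured and reductive elimination forms the aryl–C(sp3) bond, giving a mirror-symmetric (prochiral) oxetane.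

**Step 5**
Reactants: 9 phloroglucinol (benzene-1,3,5-triol)
Product: 10 3,5-bis(tert-butyldimethylsilyloxy)phenol
Conditions: TBSCl (2.0 equiv), imidazole (2.2 equiv), DMF, 0 °C to rt; chromatographic separation, mono- and tris-ethers recycled
Reagents that add atoms: tert-butyldimethylsilyl chloride, CC(C)(C)[Si](C)(C)Cl
Why: Statistical twofold silylation of threefold-symmetric phloroglucinol leaves one free OH as the nucleophile for step 6 and keeps ring A electron-rich for the later Friedel–Crafts closure.

**Step 6 (key step)**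
Reactants: 8 3-[4-(tert-butyldimethylsilyloxy)-2-methoxy-5-(3-methylbut-2-en-1-yl)phenyl]oxetane; 10 3,5-bis(tert-butyldimethylsilyloxy)phenol
Product: 11 (R)-3-[3,5-bis(tert-butyldimethylsilyloxy)phenoxy]-2-[4-(tert-butyldimethylsilyloxy)-2-methoxy-5-(3-methylbut-2-en-1-yl)phenyl]propan-1-ol
Conditions: (S)-STRIP (10 mol %), 10 (1.5 equiv), toluene, 4 Å MS, 50 °C
Reagents that add atoms: none
Why: Proposed new method: the chiral phosphoric acid protonates or hydrogen-bonds the oxetane oxygen while its P=O oxygen binds the phenol O–H, so the phenol oxygen attacks one of the two enantiotopic CH2–O carbons by SN2 inside the chiral pocket and the C3 stereocentre is set by which CH2 is attacked (the stereocentre itself is not a reacting atom, so it cannot be scrambled in this event), O-attack being favoured over ring-carbon attack because the nucleophile is delivered through the hydrogen-bonded O–H and the ring carbons of 10 are shielded by OTBS groups; the closest known reaction type is the chiral-phosphoric-acid-catalysed desymmetrising opening of 3-substituted oxetanes (intermolecular with heteroaryl thiols, intramolecular with tethered O–H nucleophiles).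

**Step 7**
Reactants: 11 (R)-3-[3,5-bis(tert-butyldimethylsilyloxy)phenoxy]-2-[4-(tert-butyldimethylsilyloxy)-2-methoxy-5-(3-methylbut-2-en-1-yl)phenyl]propan-1-ol
Product: 13 (S)-3-[3,5-bis(tert-butyldimethylsilyloxy)phenoxy]-2-[4-(tert-butyldimethylsilyloxy)-2-methoxy-5-(3-methylbut-2-en-1-yl)phenyl]propanoic acid, via (S)-aldehyde 12 (not isolated)
Conditions: TEMPO (20 mol %), PhI(OAc)2 (2.4 equiv), MeCN/H2O 1:1, 0 °C to rt
Reagents that add atoms: water, O
Why: Oxoammonium (TEMPO/PhI(OAc)2) oxidation of the primary alcohol through the aldehyde hydrate in a weakly acidic medium, where neither enolisation of aldehyde 12 nor β-elimination of its aryloxy group is expected to compete with the in-situ hydrate oxidation, so the stereocentre should be carried through unchanged (the descriptor changes from R to S only because the CIP priorities change).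

**Step 8**
Reactants: 13 (S)-3-[3,5-bis(tert-butyldimethylsilyloxy)phenoxy]-2-[4-(tert-butyldimethylsilyloxy)-2-methoxy-5-(3-methylbut-2-en-1-yl)phenyl]propanoic acid
Product: 15 (S)-5,7-bis(tert-butyldimethylsilyloxy)-3-[4-(tert-butyldimethylsilyloxy)-2-methoxy-5-(3-methylbut-2-en-1-yl)phenyl]chroman-4-one, via mixed trifluoroacetic anhydride 14 (not isolated)
Conditions: TFAA (1.2 equiv), CH2Cl2 (0.02 M), −20 to 0 °C; NaHCO3 quench
Reagents that add atoms: none
Why: Intramolecular Friedel–Crafts acylation through the mixed anhydride, in which the trioxygenated ring A attacks from either of its two equivalent positions ortho to the ether oxygen (one regioisomer, ring C closed) and the base-free, cold medium disfavours ketene formation, so the C3 configuration should be retained; loss of the O5 silyl group here would be harmless.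

**Step 9**
Reactants: 15 (S)-5,7-bis(tert-butyldimethylsilyloxy)-3-[4-(tert-butyldimethylsilyloxy)-2-methoxy-5-(3-methylbut-2-en-1-yl)phenyl]chroman-4-one
Product: 16 (3S)-5,7-dihydroxy-3-[4-hydroxy-2-methoxy-5-(3-methylbut-2-en-1-yl)phenyl]chroman-4-one (CNP0265203.1)
Conditions: KHF2 (4 equiv), MeOH/THF, rt
Reagents that add atoms: none
Why: Fluoride-driven cleavage of the three aryl silyl ethers (strong Si–F bond) in a weakly acidic bifluoride medium that avoids the base-induced enolisation and retro-oxa-Michael opening that racemise isoflavanones, and that leaves the prenyl group and the neighbouring free phenol uncyclised.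

**Compound list**
1 | 4-bromo-3-methoxyphenol | COc1cc(O)ccc1Br | starting material
2 | tert-butyl 2-methylbut-3-en-2-yl carbonate | CC(C)(C)OC(=O)OC(C)(C)C=C | starting material
3 | 1-bromo-2-methoxy-4-[(2-methylbut-3-en-2-yl)oxy]benzene | COc1cc(OC(C)(C)C=C)ccc1Br | intermediate
4 | 4-bromo-3-methoxy-6-(3-methylbut-2-en-1-yl)cyclohexa-2,4-dien-1-one (ortho-dienone, not isolated) | O=C1C=C(OC)C(Br)=CC1CC=C(C)C | intermediate
5 | 4-bromo-5-methoxy-2-(3-methylbut-2-en-1-yl)phenol | COc1cc(O)c(CC=C(C)C)cc1Br | intermediate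
6 | [4-bromo-5-methoxy-2-(3-methylbut-2-en-1-yl)phenoxy](tert-butyl)dimethylsilane | COc1cc(O[Si](C)(C)C(C)(C)C)c(CC=C(C)C)cc1Br | intermediate
7 | 3-bromooxetane | BrC1COC1 | starting material
8 | 3-[4-(tert-butyldimethylsilyloxy)-2-methoxy-5-(3-methylbut-2-en-1-yl)phenyl]oxetane | COc1cc(O[Si](C)(C)C(C)(C)C)c(CC=C(C)C)cc1C1COC1 | intermediate
9 | phloroglucinol | Oc1cc(O)cc(O)c1 | starting material
10 | 3,5-bis(tert-butyldimethylsilyloxy)phenol | CC(C)(C)[Si](C)(C)Oc1cc(O)cc(O[Si](C)(C)C(C)(C)C)c1 | intermediate
11 | (R)-3-[3,5-bis(tert-butyldimethylsilyloxy)phenoxy]-2-[4-(tert-butyldimethylsilyloxy)-2-methoxy-5-(3-methylbut-2-en-1-yl)phenyl]propan-1-ol | COc1cc(O[Si](C)(C)C(C)(C)C)c(CC=C(C)C)cc1[C@@H](COc2cc(O[Si](C)(C)C(C)(C)C)cc(O[Si](C)(C)C(C)(C)C)c2)CO | intermediate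
12 | (S)-3-[3,5-bis(tert-butyldimethylsilyloxy)phenoxy]-2-[4-(tert-butyldimethylsilyloxy)-2-methoxy-5-(3-methylbut-2-en-1-yl)phenyl]propanal (not isolated) | COc1cc(O[Si](C)(C)C(C)(C)C)c(CC=C(C)C)cc1[C@@H](COc2cc(O[Si](C)(C)C(C)(C)C)cc(O[Si](C)(C)C(C)(C)C)c2)C=O | intermediate
13 | (S)-3-[3,5-bis(tert-butyldimethylsilyloxy)phenoxy]-2-[4-(tert-butyldimethylsilyloxy)-2-methoxy-5-(3-methylbut-2-en-1-yl)phenyl]propanoic acid | COc1cc(O[Si](C)(C)C(C)(C)C)c(CC=C(C)C)cc1[C@@H](COc2cc(O[Si](C)(C)C(C)(C)C)cc(O[Si](C)(C)C(C)(C)C)c2)C(=O)O | intermediate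
14 | mixed anhydride of 13 with trifluoroacetic acid, (S) (not isolated) | COc1cc(O[Si](C)(C)C(C)(C)C)c(CC=C(C)C)cc1[C@@H](COc2cc(O[Si](C)(C)C(C)(C)C)cc(O[Si](C)(C)C(C)(C)C)c2)C(=O)OC(=O)C(F)(F)F | intermediate
15 | (S)-5,7-bis(tert-butyldimethylsilyloxy)-3-[4-(tert-butyldimethylsilyloxy)-2-methoxy-5-(3-methylbut-2-en-1-yl)phenyl]chroman-4-one | COc1cc(O[Si](C)(C)C(C)(C)C)c(CC=C(C)C)cc1[C@H]1COc2cc(O[Si](C)(C)C(C)(C)C)cc(O[Si](C)(C)C(C)(C)C)c2C1=O | intermediate
16 | (3S)-5,7-dihydroxy-3-[4-hydroxy-2-methoxy-5-(3-methylbut-2-en-1-yl)phenyl]chroman-4-one | COc1cc(O)c(CC=C(C)C)cc1[C@H]1COc2cc(O)cc(O)c2C1=O | target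

**Step count and risk**
Total steps: 9. Longest linear sequence: 8 (steps 1–4 and 6–9; step 5 is a one-step side branch).

The three steps most likely to fail:

Step 6 (oxetane opening by a phenol). A phenol is a weaker nucleophile than the thiols known to work. The product alcohol, the ring carbons of 10, or the ortho-methoxy oxygen of 8 (which would give a dihydrobenzofuran) may compete, and the ee is unknown. The fallback sets out from 8 and comes back at 11. Oxetane 8 is opened with TMSBr under a chiral tert-leucine-derived arylpyrrolidine squaramide hydrogen-bond-donor catalyst (TBME, −80 °C), a desymmetrisation known for 3-aryloxetanes, to give the (R)-bromo silyl ether F4. Phenol 10 is then O-alkylated with it (Cs2CO3, DMF, 40 °C) to give the trimethylsilyl ether F5, and aqueous citric acid in MeOH removes the trimethylsilyl group to return 11.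

Step 8 (Friedel–Crafts closure). Risks are partial racemisation through an acylium or ketene, addition of trifluoroacetic acid to the prenyl alkene, and C-trifluoroacetylation of ring A. The fallback sets out from 11 and comes back at 15, bypassing the carboxylic acid altogether. Ring A of 11 is iodinated ortho to the ether oxygen (NIS, CH2Cl2, −40 °C) to give the (R)-iodo alcohol F6. Buffered Dess–Martin oxidation gives the (S)-iodo aldehyde F7, used crude. An intramolecular Nozaki–Hiyama–Kishi reaction (CrCl2 4 equiv, NiCl2 2 mol %, DMF, rt) forms the C4–C4a bond under neutral conditions and gives the (3S)-isoflavan-4-ol F8 as a mixture of C4 epimers. A second Dess–Martin oxidation returns 15.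

Step 4 (reductive coupling). An electron-rich, ortho-substituted aryl bromide may give mainly hydrodehalogenation or oxetane homocoupling. The fallback sets out from 6 and comes back at 8 by building the oxetane instead of coupling it. α-Arylation of diethyl malonate with 6 (Pd(OAc)2, P(t-Bu)3·HBF4, K3PO4, toluene, 80 °C) gives the diethyl arylmalonate F1. Reduction with i-Bu2AlH (CH2Cl2, −78 to 0 °C) gives the prochiral 2-arylpropane-1,3-diol F2. One-pot treatment with n-BuLi and TsCl, then n-BuLi (THF, 0 to 60 °C), closes the ring through the monotosylate F3 and gives 8.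

**Further compounds**
F1 | step 4 | diethyl 2-[4-(tert-butyldimethylsilyloxy)-2-methoxy-5-(3-methylbut-2-en-1-yl)phenyl]malonate | COc1cc(O[Si](C)(C)C(C)(C)C)c(CC=C(C)C)cc1C(C(=O)OCC)C(=O)OCC
F2 | step 4 | 2-[4-(tert-butyldimethylsilyloxy)-2-methoxy-5-(3-methylbut-2-en-1-yl)phenyl]propane-1,3-diol | COc1cc(O[Si](C)(C)C(C)(C)C)c(CC=C(C)C)cc1C(CO)CO
F3 | step 4 | racemic mono-p-toluenesulfonate of diol F2 | COc1cc(O[Si](C)(C)C(C)(C)C)c(CC=C(C)C)cc1C(CO)COS(=O)(=O)c1ccc(C)cc1
F4 | step 6 | (R)-{3-bromo-2-[4-(tert-butyldimethylsilyloxy)-2-methoxy-5-(3-methylbut-2-en-1-yl)phenyl]propoxy}trimethylsilane | COc1cc(O[Si](C)(C)C(C)(C)C)c(CC=C(C)C)cc1[C@@H](CBr)CO[Si](C)(C)C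
F5 | step 6 | trimethylsilyl ether of 11, (S) by CIP | COc1cc(O[Si](C)(C)C(C)(C)C)c(CC=C(C)C)cc1[C@@H](COc2cc(O[Si](C)(C)C(C)(C)C)cc(O[Si](C)(C)C(C)(C)C)c2)CO[Si](C)(C)C
F6 | step 8 | (R)-3-[3,5-bis(tert-butyldimethylsilyloxy)-2-iodophenoxy]-2-[4-(tert-butyldimethylsilyloxy)-2-methoxy-5-(3-methylbut-2-en-1-yl)phenyl]propan-1-ol | COc1cc(O[Si](C)(C)C(C)(C)C)c(CC=C(C)C)cc1[C@@H](COc2cc(O[Si](C)(C)C(C)(C)C)cc(O[Si](C)(C)C(C)(C)C)c2I)CO
F7 | step 8 | (S)-3-[3,5-bis(tert-butyldimethylsilyloxy)-2-iodophenoxy]-2-[4-(tert-butyldimethylsilyloxy)-2-methoxy-5-(3-methylbut-2-en-1-yl)phenyl]propanal | COc1cc(O[Si](C)(C)C(C)(C)C)c(CC=C(C)C)cc1[C@@H](COc2cc(O[Si](C)(C)C(C)(C)C)cc(O[Si](C)(C)C(C)(C)C)c2I)C=O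
F8 | step 8 | (3S)-5,7-bis(tert-butyldimethylsilyloxy)-3-[4-(tert-butyldimethylsilyloxy)-2-methoxy-5-(3-methylbut-2-en-1-yl)phenyl]chroman-4-ol (C4 epimers) | COc1cc(O[Si](C)(C)C(C)(C)C)c(CC=C(C)C)cc1[C@H]1COc2cc(O[Si](C)(C)C(C)(C)C)cc(O[Si](C)(C)C(C)(C)C)c2C1O
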